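**Retrosynthetic overview**

1. Last disconnections: the aryl O-silyl group and the lactone bond C2–O1 of the (4R)-4-aryl-3,4-dihydrocoumarin, which lead back to the hydroxy ester 15.
2. The strategy rests on the orcinol-type benzene ring C4a–C5–C6–C7–C8–C8a (methyl on C5, 2-pyranone on C6, oxygen on C7 and C8a). It is a folded polyketide chain and is opened at C5–C6: aldol cyclisation–aromatisation of triketone 13 gives 15, with the pyranone as the preformed head of the chain.
3. In 13 the carbon that becomes C4a already carries C4 with its aryl group and the CH2CO2Me arm. The ring can therefore only form with the side chain next to the C5 methyl, and nothing has to be attached later to a resorcinol that would also offer C8, the position between the two hydroxyls.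
4. 13 is made by C-acylation of the bis(silyl enol ether) 8 of a 3-substituted acetylacetone with pyranonylacetyl chloride 11. The stereocentre comes from a carbene-catalysed oxidative [3+3] annulation of acetylacetone with 4-silyloxycinnamaldehyde.
5. Ring order: pyranone (bought) → dihydropyranone 6 (temporary, opened again) → benzene ring (step 9) → lactone ring (step 10).

Key step: step 9

Remark on stereochemistry: the sense of induction of the triazolium catalyst in step 3 is not predicted here. The catalyst antipode that gives (4R)-6 is to be used; both antipodes derive from the two enantiomers of cis-1-amino-2-indanol.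

Remark on 13 and 14: 13 is drawn as one triketo tautomer and 14 without ring configuration. Their enolisable or stereorandom ring carbons all become aromatic, so this has no consequence.

**Step 1**
Reactants: 1 4-hydroxybenzaldehyde
Product: 2 4-[(triisopropylsilyl)oxy]benzaldehyde
Conditions: TIPSCl, imidazole, DMF, 23 °C
Reagents that add atoms: triisopropylsilyl chloride, CC(C)[Si](Cl)(C(C)C)C(C)C
Why: Imidazole-promoted O-silylation of the phenol (silyl ether protection); the bulky triisopropylsilyl ether is chosen because it has to survive amine bases, silyl triflate and DBU later on.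

**Step 2**
Reactants: 2 4-[(triisopropylsilyl)oxy]benzaldehyde; 3 (triphenylphosphoranylidene)acetaldehyde
Product: 4 (2E)-3-{4-[(triisopropylsilyl)oxy]phenyl}prop-2-enal
Conditions: PhMe, 80 °C
Reagents that add atoms: none
Why: Wittig olefination with the formyl-stabilised ylide should give the (E)-enal, and only a slight excess of ylide is used so that the product enal is not homologated a second time.

**Step 3**
Reactants: 4 (2E)-3-{4-[(triisopropylsilyl)oxy]phenyl}prop-2-enal; 5 acetylacetone (pentane-2,4-dione)
Product: 6 (4R)-5-acetyl-6-methyl-4-{4-[(triisopropylsilyl)oxy]phenyl}-3,4-dihydro-2H-pyran-2-one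
Conditions: aminoindanol-derived N-mesityl triazolium chloride (10 mol %), DBU (20 mol %), 3,3',5,5'-tetra-tert-butyldiphenoquinone (1.1 equiv), PhMe, 23 °C
Reagents that add atoms: none
Why: NHC-catalysed oxidative [3+3] annulation, in which the carbene–enal adduct is oxidised by the diphenoquinone to an α,β-unsaturated acyl azolium, the enol of 5 adds to its β-carbon (Michael or Coates–Claisen pathway) and O-acylation of the enol closes the lactone and frees the carbene; the stereocentre is set by the chiral carbene, which must direct the enol carbon to the Re face of C-β (4R), and the symmetric diketone has only its central carbon as nucleophilic site.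

**Step 4**
Reactants: 6 (4R)-5-acetyl-6-methyl-4-{4-[(triisopropylsilyl)oxy]phenyl}-3,4-dihydro-2H-pyran-2-one
Product: 7 methyl (3S)-4-acetyl-5-oxo-3-{4-[(triisopropylsilyl)oxy]phenyl}hexanoate
Conditions: MeOH, DMAP (10 mol %), 23 °C
Reagents that add atoms: methanol, CO
Why: DMAP-catalysed methanolysis (transesterification) of the enol lactone, an activated acyl donor, releases the 2-substituted 1,3-diketone and the methyl ester; the stereocentre is β to every carbonyl and is untouched (the descriptor becomes S only because the CIP priorities change).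

**Step 5**
Reactants: 7 methyl (3S)-4-acetyl-5-oxo-3-{4-[(triisopropylsilyl)oxy]phenyl}hexanoate
Product: 8 methyl (3R)-3-{4-[(triisopropylsilyl)oxy]phenyl}-5-[(trimethylsilyl)oxy]-4-{1-[(trimethylsilyl)oxy]ethenyl}hex-4-enoate (geometry of the 4-ene not defined)
Conditions: TMSOTf (2.5 equiv), Et3N (3.5 equiv), Et2O, 0 to 23 °C; pentane extraction, used crude
Reagents that add atoms: trimethylsilyl trifluoromethanesulfonate, C[Si](C)(C)OS(=O)(=O)C(F)(F)F
Why: Soft enolisation with silyl triflate and amine turns the 1,3-diketone into its 1,3-bis(silyl enol ether) without strong base, so the ester is neither enolised nor attacked by the diketone terminus, as a lithium dianion would risk through intramolecular Claisen closure.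

**Step 6**
Reactants: 9 4-methoxy-6-methyl-2H-pyran-2-one
Product: 10 (4-methoxy-2-oxo-2H-pyran-6-yl)acetic acid
Conditions: LDA, THF, −78 °C; CO2 (excess); 1 M HCl, 0 °C
Reagents that add atoms: carbon dioxide, O=C=O
Why: Lateral (vinylogous) deprotonation of the 6-methyl group gives the extended enolate, which is carboxylated at the exocyclic carbon; excess carbon dioxide and a cold acidic work-up limit proton exchange with the product and decarboxylation.

**Step 7**
Reactants: 10 (4-methoxy-2-oxo-2H-pyran-6-yl)acetic acid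
Product: 11 (4-methoxy-2-oxo-2H-pyran-6-yl)acetyl chloride
Conditions: (COCl)2, DMF (cat.), CH2Cl2, 0 to 23 °C; evaporate, use at once
Reagents that add atoms: oxalyl chloride, O=C(Cl)C(=O)Cl
Why: Acid chloride formation through the chloroiminium (Vilsmeier-type) activator under base-free conditions, so that the acidic methylene next to the pyranone is not deprotonated to a ketene.

**Step 8**
Reactants: 8 methyl (3R)-3-{4-[(triisopropylsilyl)oxy]phenyl}-5-[(trimethylsilyl)oxy]-4-{1-[(trimethylsilyl)oxy]ethenyl}hex-4-enoate; 11 (4-methoxy-2-oxo-2H-pyran-6-yl)acetyl chloride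
Product: 13 methyl (3S)-4-acetyl-8-(4-methoxy-2-oxo-2H-pyran-6-yl)-5,7-dioxo-3-{4-[(triisopropylsilyl)oxy]phenyl}octanoate, via C-4 silyl enol ether 12 (not isolated)
Conditions: CH2Cl2, −78 to 20 °C (TMSOTf 10 mol % if slow); 0.1 M HCl, THF, 0 °C
Reagents that add atoms: none
Why: Mukaiyama-type Claisen C-acylation of the 1,3-bis(silyl enol ether) at its unhindered terminal methylene carbon by the acid chloride, run without base because an enolate dianion would deprotonate the more acidic pyranone-flanked methylene of the acyl donor instead of attacking it; dilute acid then removes the remaining enol silyl group of 12.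

**Step 9**
Reactants: 13 methyl (3S)-4-acetyl-8-(4-methoxy-2-oxo-2H-pyran-6-yl)-5,7-dioxo-3-{4-[(triisopropylsilyl)oxy]phenyl}octanoate
Product: 15 methyl (3R)-3-[4,6-dihydroxy-3-(4-methoxy-2-oxo-2H-pyran-6-yl)-2-methylphenyl]-3-{4-[(triisopropylsilyl)oxy]phenyl}propanoate, via cyclic aldol 14 (not isolated)
Conditions: DBU (2.5 equiv), THF (0.02 M), 0 to 23 °C; AcOH
Reagents that add atoms: none
Why: DBU enolises the C-8 methylene, the only carbon acid flanked by a ketone and by the vinylogous ester of the pyranone that can reach a carbonyl through a six-membered transition state; it adds to the acetyl carbonyl on C-4 (intramolecular aldol addition, 6-(enolendo)-exo-trig, ring made of C-8, C-7, C-6, C-5, C-4 and the acetyl carbon) to give 14, which loses water by E1cB and tautomerises irreversibly to the resorcinol. The closest known reaction type is the biomimetic aldol cyclisation–aromatisation of 3,5,7-triketo esters and 1,3,5,7-tetraketones to orsellinate-type resorcinols under mild base. No stereocentre is created: C-3 is β to every carbonyl and should keep its configuration, and the stereorandom ring carbons of 14 all become aromatic. The step needs the C-8-to-acetyl aldol to win over the aldol of the acetyl methyl onto C-7 and over Claisen attack of C-6 on the methyl ester; the first is secured by the far higher acidity of the pyranone-flanked methylene, the second by the non-nucleophilic amine base, under which acylation of a stabilised diketonate by an ester is slow. The 2-substituted 1,3-diketone is little enolised, so the acetyl group remains a true ketone electrophile. Since the carbon that becomes C4a already bears the side chain, the ring can form in one orientation only; any lactone 16 formed at this stage is carried into step 10.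

**Step 10**
Reactants: 15 methyl (3R)-3-[4,6-dihydroxy-3-(4-methoxy-2-oxo-2H-pyran-6-yl)-2-methylphenyl]-3-{4-[(triisopropylsilyl)oxy]phenyl}propanoate
Product: 16 (4R)-7-hydroxy-6-(4-methoxy-2-oxo-2H-pyran-6-yl)-5-methyl-4-{4-[(triisopropylsilyl)oxy]phenyl}-3,4-dihydro-2H-chromen-2-one
Conditions: p-TsOH·H2O (10 mol %), PhMe, 4 Å MS, 80 °C
Reagents that add atoms: none
Why: Acid-catalysed intramolecular transesterification (lactonisation), in which only the hydroxyl ortho to the side chain can reach the ester through a six-membered transition state and the flanking methyl and benzylic aryl groups favour the folded conformer; the stereocentre is not involved.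

**Step 11**
Reactants: 16 (4R)-7-hydroxy-6-(4-methoxy-2-oxo-2H-pyran-6-yl)-5-methyl-4-{4-[(triisopropylsilyl)oxy]phenyl}-3,4-dihydro-2H-chromen-2-one
Product: 17 (4R)-7-hydroxy-4-(4-hydroxyphenyl)-6-(4-methoxy-2-oxo-2H-pyran-6-yl)-5-methyl-3,4-dihydro-2H-chromen-2-one
Conditions: TBAF, AcOH, THF, 0 °C
Reagents that add atoms: none
Why: Fluoride-induced cleavage of the aryl silyl ether, buffered with acetic acid so that the phenolic lactone is not opened, should give the target.

**Compound list**

1 | 4-hydroxybenzaldehyde | O=Cc1ccc(O)cc1 | starting material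
2 | 4-[(triisopropylsilyl)oxy]benzaldehyde | O=Cc1ccc(O[Si](C(C)C)(C(C)C)C(C)C)cc1 | intermediate
3 | (triphenylphosphoranylidene)acetaldehyde | O=CC=P(c1ccccc1)(c1ccccc1)c1ccccc1 | starting material
4 | (2E)-3-{4-[(triisopropylsilyl)oxy]phenyl}prop-2-enal | O=C/C=C/c1ccc(O[Si](C(C)C)(C(C)C)C(C)C)cc1 | intermediate
5 | acetylacetone (pentane-2,4-dione) | CC(=O)CC(C)=O | starting material
6 | (4R)-5-acetyl-6-methyl-4-{4-[(triisopropylsilyl)oxy]phenyl}-3,4-dihydro-2H-pyran-2-one | CC(=O)C1=C(C)OC(=O)C[C@@H]1c1ccc(O[Si](C(C)C)(C(C)C)C(C)C)cc1 | intermediate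
7 | methyl (3S)-4-acetyl-5-oxo-3-{4-[(triisopropylsilyl)oxy]phenyl}hexanoate | COC(=O)C[C@H](c1ccc(O[Si](C(C)C)(C(C)C)C(C)C)cc1)C(C(C)=O)C(C)=O | intermediate
8 | methyl (3R)-3-{4-[(triisopropylsilyl)oxy]phenyl}-5-[(trimethylsilyl)oxy]-4-{1-[(trimethylsilyl)oxy]ethenyl}hex-4-enoate | COC(=O)C[C@H](c1ccc(O[Si](C(C)C)(C(C)C)C(C)C)cc1)C(C(=C)O[Si](C)(C)C)=C(C)O[Si](C)(C)C | intermediate
9 | 4-methoxy-6-methyl-2H-pyran-2-one | COc1cc(C)oc(=O)c1 | starting material
10 | (4-methoxy-2-oxo-2H-pyran-6-yl)acetic acid | COc1cc(CC(=O)O)oc(=O)c1 | intermediate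
11 | (4-methoxy-2-oxo-2H-pyran-6-yl)acetyl chloride | COc1cc(CC(=O)Cl)oc(=O)c1 | intermediate
12 | methyl (3R)-8-(4-methoxy-2-oxo-2H-pyran-6-yl)-5,7-dioxo-3-{4-[(triisopropylsilyl)oxy]phenyl}-4-{1-[(trimethylsilyl)oxy]ethylidene}octanoate | COC(=O)C[C@H](c1ccc(O[Si](C(C)C)(C(C)C)C(C)C)cc1)C(=C(C)O[Si](C)(C)C)C(=O)CC(=O)Cc1cc(OC)cc(=O)o1 | intermediate
13 | methyl (3S)-4-acetyl-8-(4-methoxy-2-oxo-2H-pyran-6-yl)-5,7-dioxo-3-{4-[(triisopropylsilyl)oxy]phenyl}octanoate | COC(=O)C[C@H](c1ccc(O[Si](C(C)C)(C(C)C)C(C)C)cc1)C(C(C)=O)C(=O)CC(=O)Cc1cc(OC)cc(=O)o1 | intermediate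
14 | methyl (3S)-3-[6-hydroxy-5-(4-methoxy-2-oxo-2H-pyran-6-yl)-6-methyl-2,4-dioxocyclohexyl]-3-{4-[(triisopropylsilyl)oxy]phenyl}propanoate | COC(=O)C[C@H](c1ccc(O[Si](C(C)C)(C(C)C)C(C)C)cc1)C1C(=O)CC(=O)C(c2cc(OC)cc(=O)o2)C1(C)O | intermediate
15 | methyl (3R)-3-[4,6-dihydroxy-3-(4-methoxy-2-oxo-2H-pyran-6-yl)-2-methylphenyl]-3-{4-[(triisopropylsilyl)oxy]phenyl}propanoate | COC(=O)C[C@H](c1ccc(O[Si](C(C)C)(C(C)C)C(C)C)cc1)c1c(O)cc(O)c(-c2cc(OC)cc(=O)o2)c1C | intermediate
16 | (4R)-7-hydroxy-6-(4-methoxy-2-oxo-2H-pyran-6-yl)-5-methyl-4-{4-[(triisopropylsilyl)oxy]phenyl}-3,4-dihydro-2H-chromen-2-one | COc1cc(-c2c(O)cc3c(c2C)[C@@H](c2ccc(O[Si](C(C)C)(C(C)C)C(C)C)cc2)CC(=O)O3)oc(=O)c1 | intermediate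
17 | (4R)-7-hydroxy-4-(4-hydroxyphenyl)-6-(4-methoxy-2-oxo-2H-pyran-6-yl)-5-methyl-3,4-dihydro-2H-chromen-2-one | COc1cc(-c2c(O)cc3c(c2C)[C@@H](c2ccc(O)cc2)CC(=O)O3)oc(=O)c1 | target

Total step count: 11. Longest linear sequence: 9 steps (steps 1–5 and 8–11); steps 6 and 7 form the short branch.

**Steps most likely to fail**

Step 8 (union of the two halves). The twisted diene 8 may lose its silyl groups to traces of HCl, or be acylated on oxygen, faster than its terminal carbon attacks 11; loss of HCl from 11 to the ketene is a further drain. The fallback replaces the silyl enol ether by polyanion acylation; it sets out from 6 and 10 and returns at 16. Lactone 6 is hydrolysed (LiOH, THF–H2O, 0 °C) to (3S)-4-acetyl-5-oxo-3-{4-[(triisopropylsilyl)oxy]phenyl}hexanoic acid F1, and 10 is esterified with trimethylsilyldiazomethane to methyl (4-methoxy-2-oxo-2H-pyran-6-yl)acetate F2. F1 is converted with LDA (3.2 equiv, THF, −78 to 0 °C) into its trilithium salt (carboxylate, diketonate, terminal carbanion). The preformed lithium enolate of F2 (LiHMDS, 1 equiv) is added and the mixture is warmed from 0 to 23 °C. Acylation of β-diketone polyanions by esters that are present as their enolate salts is a known route to polyketones, and the pre-deprotonated ester keeps the chiral fragment from being consumed as a base. Acidification should give (3S)-4-acetyl-8-(4-methoxy-2-oxo-2H-pyran-6-yl)-5,7-dioxo-3-{4-[(triisopropylsilyl)oxy]phenyl}octanoic acid F3. Its carboxylate cannot undergo Claisen closure, and aqueous K2CO3 (pH about 10, 23 °C) should bring about the same aldol aromatisation to (3R)-3-[4,6-dihydroxy-3-(4-methoxy-2-oxo-2H-pyran-6-yl)-2-methylphenyl]-3-{4-[(triisopropylsilyl)oxy]phenyl}propanoic acid F4, which is closed to 16 under the conditions of step 10.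

Step 9 (key step). Addition of the C-8 carbanion to the flanked acetyl carbonyl may be too slow, so that retro-Claisen cleavage of the 2-substituted 1,3-diketone, Claisen closure onto the ester or retro-Michael loss of the side chain (with erosion of the stereocentre) take over. The fallback replaces aldol addition to a ketone by addition–elimination at an enol-lactone carbon; it sets out from 6 and 11 and returns at 16. Lactone 6 is silylated on its acetyl group (TMSOTf 1.2 equiv, Et3N, CH2Cl2, 0 °C) to (4R)-6-methyl-4-{4-[(triisopropylsilyl)oxy]phenyl}-5-{1-[(trimethylsilyl)oxy]ethenyl}-3,4-dihydro-2H-pyran-2-one F5. This is C-acylated by 11 (ZnCl2 or BiCl3–ZnI2 cat., CH2Cl2; Mukaiyama-type acylation of a silyl enol ether) to (4R)-5-[4-(4-methoxy-2-oxo-2H-pyran-6-yl)-3-oxobutanoyl]-6-methyl-4-{4-[(triisopropylsilyl)oxy]phenyl}-3,4-dihydro-2H-pyran-2-one F6. In F6 the carbon that becomes C5 is the β-carbon of a β-acyloxy enone. With DBU the pyranone-flanked carbanion should add to it (6-endo-trig conjugate addition), the lactone carboxylate is expelled and tautomerisation gives the hydroxy acid F4 of the first fallback, which is closed to 16 as in step 10. The same C5–C6 bond is formed, with carboxylate in place of hydroxide as the leaving group and without a free ester in the molecule.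

Step 3 (stereocentre). Enantiofacial discrimination at C-β of the acyl azolium may fall short, or the acyl azolium may be consumed by O-acylation of the bisphenol that the oxidant leaves. The fallback uses isothiourea Lewis-base catalysis without an oxidant; it sets out from 4 (with 5) and returns at 6. Pinnick oxidation of 4 (NaClO2, NaH2PO4, 2-methyl-2-butene, t-BuOH–H2O) gives (2E)-3-{4-[(triisopropylsilyl)oxy]phenyl}prop-2-enoic acid F7. Pivaloyl chloride and i-Pr2NEt convert it in the flask into (2E)-3-{4-[(triisopropylsilyl)oxy]phenyl}prop-2-enoic 2,2-dimethylpropanoic anhydride F8. With 5 and HyperBTM (10 mol %, the antipode that gives 4R; CH2Cl2, 23 °C), F8 should undergo Michael addition–lactonisation through the α,β-unsaturated acyl ammonium ion to give 6.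

**Further compounds**

F1 | step 8 | (3S)-4-acetyl-5-oxo-3-{4-[(triisopropylsilyl)oxy]phenyl}hexanoic acid | OC(=O)C[C@H](c1ccc(O[Si](C(C)C)(C(C)C)C(C)C)cc1)C(C(C)=O)C(C)=O
F2 | step 8 | methyl (4-methoxy-2-oxo-2H-pyran-6-yl)acetate | COC(=O)Cc1cc(OC)cc(=O)o1
F3 | step 8 | (3S)-4-acetyl-8-(4-methoxy-2-oxo-2H-pyran-6-yl)-5,7-dioxo-3-{4-[(triisopropylsilyl)oxy]phenyl}octanoic acid | OC(=O)C[C@H](c1ccc(O[Si](C(C)C)(C(C)C)C(C)C)cc1)C(C(C)=O)C(=O)CC(=O)Cc1cc(OC)cc(=O)o1
F4 | step 8 | (3R)-3-[4,6-dihydroxy-3-(4-methoxy-2-oxo-2H-pyran-6-yl)-2-methylphenyl]-3-{4-[(triisopropylsilyl)oxy]phenyl}propanoic acid | OC(=O)C[C@H](c1ccc(O[Si](C(C)C)(C(C)C)C(C)C)cc1)c1c(O)cc(O)c(-c2cc(OC)cc(=O)o2)c1C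
F5 | step 9 | (4R)-6-methyl-4-{4-[(triisopropylsilyl)oxy]phenyl}-5-{1-[(trimethylsilyl)oxy]ethenyl}-3,4-dihydro-2H-pyran-2-one | C=C(O[Si](C)(C)C)C1=C(C)OC(=O)C[C@@H]1c1ccc(O[Si](C(C)C)(C(C)C)C(C)C)cc1
F6 | step 9 | (4R)-5-[4-(4-methoxy-2-oxo-2H-pyran-6-yl)-3-oxobutanoyl]-6-methyl-4-{4-[(triisopropylsilyl)oxy]phenyl}-3,4-dihydro-2H-pyran-2-one | COc1cc(CC(=O)CC(=O)C2=C(C)OC(=O)C[C@@H]2c2ccc(O[Si](C(C)C)(C(C)C)C(C)C)cc2)oc(=O)c1
F7 | step 3 | (2E)-3-{4-[(triisopropylsilyl)oxy]phenyl}prop-2-enoic acid | OC(=O)/C=C/c1ccc(O[Si](C(C)C)(C(C)C)C(C)C)cc1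
F8 | step 3 | (2E)-3-{4-[(triisopropylsilyl)oxy]phenyl}prop-2-enoic 2,2-dimethylpropanoic anhydride | CC(C)(C)C(=O)OC(=O)/C=C/c1ccc(O[Si](C(C)C)(C(C)C)C(C)C)cc1
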